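Ring B is cut at C3–C4 and C1–C8a. The cut exploits that C1 (benzylic to ring C), C2 (the only stereocentre that has to be imported) and C3 (ester-bearing) are the 1,3-dipole of a 2-arylcyclopropane-1,1-diester, while C4, C4a and C8a are the formyl, ipso and ortho carbons of an O-protected syringaldehyde. One Sc(OTf)3-catalysed operation joins the two partners: (3+2) annulation to a 2,5-diaryltetrahydrofuran, then Friedel–Crafts ring switch to the 1-aryltetralin with C1 set trans to C2. The precursor is an enantioenriched trans-2-aryl-3-(silyloxymethyl)cyclopropane-1,1-diester from an organocatalytic cyclopropanation.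

Key step: step 5

Remark: ring B locants follow the aryltetralin convention (C1 bears ring C, C2 the CH2O group, C3 the ester, C4 is benzylic to ring A, ring A = C4a–C8a; TBS = tert-butyldimethylsilyl); the (S)-configured diarylprolinol silyl ether is assumed to give the (2S,3R)-formylcyclopropane, by analogy with its established sense of induction on cinnamaldehydes.

Step 1
Reactants: 1 4-(benzyloxy)-3,5-dimethoxybenzaldehyde; 2 (triphenylphosphoranylidene)acetaldehyde
Product: 3 (E)-3-[4-(benzyloxy)-3,5-dimethoxyphenyl]prop-2-enal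
Conditions: 2 (1.15 equiv), toluene, 90 °C
Reagents that add atoms: none
Why: Wittig olefination with a formyl-stabilised ylide should give the (E)-enal, and only a small excess of ylide is used so that the product enal is not homologated a second time.

Step 2
Reactants: 3 (E)-3-[4-(benzyloxy)-3,5-dimethoxyphenyl]prop-2-enal; 4 dimethyl bromomalonate
Product: 5 dimethyl (2S,3R)-2-[4-(benzyloxy)-3,5-dimethoxyphenyl]-3-formylcyclopropane-1,1-dicarboxylate
Conditions: (S)-α,α-diphenylprolinol trimethylsilyl ether (20 mol%), 2,6-lutidine (1.1 equiv), DCM, 0 °C to rt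
Reagents that add atoms: none
Why: Organocatalytic Michael-initiated ring closure via iminium then enamine activation: the (S)-catalyst blocks one face of the E-iminium of 3, the bromomalonate adds to the open face of the β-carbon and the enamine then displaces bromide, which should set both stereocentres at once (aryl carbon S, formyl carbon R) with the aryl and formyl groups trans.

Step 3
Reactants: 5 dimethyl (2S,3R)-2-[4-(benzyloxy)-3,5-dimethoxyphenyl]-3-formylcyclopropane-1,1-dicarboxylate
Product: 6 dimethyl (2S,3R)-2-[4-(benzyloxy)-3,5-dimethoxyphenyl]-3-(hydroxymethyl)cyclopropane-1,1-dicarboxylate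
Conditions: NaBH4, MeOH/THF, −30 °C; AcOH quench
Reagents that add atoms: none
Why: Chemoselective borohydride reduction of an aldehyde beside methyl esters, run cold and quenched with acid so that the alkoxide has little chance to close onto the cis ester as a bicyclic lactone; no stereocentre is touched.

Step 4
Reactants: 6 dimethyl (2S,3R)-2-[4-(benzyloxy)-3,5-dimethoxyphenyl]-3-(hydroxymethyl)cyclopropane-1,1-dicarboxylate
Product: 7 dimethyl (2S,3R)-2-[4-(benzyloxy)-3,5-dimethoxyphenyl]-3-{[(tert-butyldimethylsilyl)oxy]methyl}cyclopropane-1,1-dicarboxylate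
Conditions: TBSCl, imidazole, DMF, 0 °C (on freshly prepared 6)
Reagents that add atoms: tert-butyldimethylsilyl chloride, CC(C)(C)[Si](C)(C)Cl
Why: Silylation of a primary alcohol with a silyl chloride and imidazole is fast and needs no alkoxide, so the lactonisation-prone hydroxy diester is capped at once, and a silyl ether (unlike a side-chain benzyl ether) offers no benzylic hydrogen for hydride transfer to the C1 cation of step 5 and can fall in the final acidic step.

Step 5
Reactants: 7 dimethyl (2S,3R)-2-[4-(benzyloxy)-3,5-dimethoxyphenyl]-3-{[(tert-butyldimethylsilyl)oxy]methyl}cyclopropane-1,1-dicarboxylate; 1 4-(benzyloxy)-3,5-dimethoxybenzaldehyde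
Product: 9 dimethyl (1S,2R)-7-(benzyloxy)-1-[4-(benzyloxy)-3,5-dimethoxyphenyl]-2-{[(tert-butyldimethylsilyl)oxy]methyl}-4-hydroxy-6,8-dimethoxy-1,2,3,4-tetrahydronaphthalene-3,3-dicarboxylate (C4 epimers), via tetrahydrofuran cycloadduct 8 (not isolated)
Conditions: 1 (1.5 equiv), Sc(OTf)3 (15 mol%), 4 Å MS, ClCH2CH2Cl, 0 °C to rt, then 50 °C
Reagents that add atoms: none
Why: Proposed new method: Sc(OTf)3 chelates the geminal diester of 7 and polarises the C1–C3 bond, the carbonyl oxygen of 1 attacks benzylic C1 and the scandium malonate closes onto the oxocarbenium carbon (C3–C4), which is the established Lewis acid (3+2) annulation of aldehydes with 2-arylcyclopropane-1,1-diesters and should give tetrahydrofuran 8. On warming, the same acid should re-ionise the C1–O bond of 8, the one next to ring C and remote from the cation-destabilising diester, and C8a of ring A then attacks the C1 cation; this is the known acid rearrangement of 2,5-diaryltetrahydrofurans to 1-aryltetralins, and what is new is running both events in one flask on a 2,3-disubstituted cyclopropane. Ring B closes by intramolecular Friedel–Crafts alkylation, a six-membered closure in which the C4a–C8a arene bond becomes part of the new ring, and the arenium proton ends on the C4 alkoxide. C2 is carried over untouched from 7, whereas C1 is created from a planar benzylic cation and should be set trans to the C2 side chain under substrate control (aryl and CH2OTBS both pseudo-axial, away from the peri C8 methoxy group); the C4 carbinol is left as a mixture because step 7 erases it. The step needs (a) cleavage of the benzylic and not the C2–C3 cyclopropane bond, secured by the aryl donor, (b) ionisation of C1–O and not C4–O, secured by the diester next to C4, (c) arylation faster than loss of the C2 proton, favoured because C8a is ortho and para to methoxy groups, and (d) no regiochemical choice on ring A, whose two ortho positions are equivalent.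

Step 6
Reactants: 9 dimethyl (1S,2R)-7-(benzyloxy)-1-[4-(benzyloxy)-3,5-dimethoxyphenyl]-2-{[(tert-butyldimethylsilyl)oxy]methyl}-4-hydroxy-6,8-dimethoxy-1,2,3,4-tetrahydronaphthalene-3,3-dicarboxylate
Product: 10 dimethyl (1S,2R)-4-acetoxy-7-(benzyloxy)-1-[4-(benzyloxy)-3,5-dimethoxyphenyl]-2-{[(tert-butyldimethylsilyl)oxy]methyl}-6,8-dimethoxy-1,2,3,4-tetrahydronaphthalene-3,3-dicarboxylate (C4 epimers)
Conditions: Ac2O, pyridine, DMAP (10 mol%), DCM, 0 °C to rt
Reagents that add atoms: acetic anhydride, CC(=O)OC(C)=O
Why: DMAP-catalysed acetylation of the hindered benzylic alcohol caps the β-hydroxy malonate, which blocks retro-aldol cleavage of C3–C4 and turns the C4 oxygen into a leaving group.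

Step 7
Reactants: 10 dimethyl (1S,2R)-4-acetoxy-7-(benzyloxy)-1-[4-(benzyloxy)-3,5-dimethoxyphenyl]-2-{[(tert-butyldimethylsilyl)oxy]methyl}-6,8-dimethoxy-1,2,3,4-tetrahydronaphthalene-3,3-dicarboxylate
Product: 12 methyl (1S,2R)-7-(benzyloxy)-1-[4-(benzyloxy)-3,5-dimethoxyphenyl]-2-{[(tert-butyldimethylsilyl)oxy]methyl}-6,8-dimethoxy-1,2-dihydronaphthalene-3-carboxylate, via lithium carboxylate 11 (not isolated)
Conditions: LiCl (4 equiv), H2O (2 equiv), DMSO, 140 °C, argon
Reagents that add atoms: none
Why: Krapcho dealkoxycarbonylation, in which chloride demethylates one ester by SN2 attack at the methyl group and the β-acetoxy carboxylate 11 then loses CO2 and acetate (decarboxylative elimination, or E1cB from the ester enolate), should give the conjugated C3=C4 ester and remove the undefined C4 centre without involving C1 or C2.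

Step 8
Reactants: 12 methyl (1S,2R)-7-(benzyloxy)-1-[4-(benzyloxy)-3,5-dimethoxyphenyl]-2-{[(tert-butyldimethylsilyl)oxy]methyl}-6,8-dimethoxy-1,2-dihydronaphthalene-3-carboxylate
Product: 14 methyl (1S,2R)-7-hydroxy-1-(4-hydroxy-3,5-dimethoxyphenyl)-2-(hydroxymethyl)-6,8-dimethoxy-1,2-dihydronaphthalene-3-carboxylate, via diphenol silyl ether 13 (not isolated)
Conditions: BCl3 (6 equiv), C6HMe5 (6 equiv), DCM, −78 °C; then MeOH, −78 °C to rt
Reagents that add atoms: none
Why: BCl3 with pentamethylbenzene as a non-basic benzyl cation scavenger should cleave the two aryl benzyl ethers at low temperature without touching the aryl methyl ethers, the methyl ester or the C3=C4 bond, and the HCl/methanol formed in the quench should then solvolyse the primary silyl ether (acid-mediated desilylation).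

Compound list
1 | 4-(benzyloxy)-3,5-dimethoxybenzaldehyde | O=Cc1cc(OC)c(OCc2ccccc2)c(OC)c1 | starting material
2 | (triphenylphosphoranylidene)acetaldehyde | O=CC=P(c1ccccc1)(c1ccccc1)c1ccccc1 | starting material
3 | (E)-3-[4-(benzyloxy)-3,5-dimethoxyphenyl]prop-2-enal | O=C/C=C/c1cc(OC)c(OCc2ccccc2)c(OC)c1 | intermediate
4 | dimethyl bromomalonate | COC(=O)C(Br)C(=O)OC | starting material
5 | dimethyl (2S,3R)-2-[4-(benzyloxy)-3,5-dimethoxyphenyl]-3-formylcyclopropane-1,1-dicarboxylate | COC(=O)C1(C(=O)OC)[C@H](c2cc(OC)c(OCc3ccccc3)c(OC)c2)[C@H]1C=O | intermediate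
6 | dimethyl (2S,3R)-2-[4-(benzyloxy)-3,5-dimethoxyphenyl]-3-(hydroxymethyl)cyclopropane-1,1-dicarboxylate | COC(=O)C1(C(=O)OC)[C@H](c2cc(OC)c(OCc3ccccc3)c(OC)c2)[C@H]1CO | intermediate
7 | dimethyl (2S,3R)-2-[4-(benzyloxy)-3,5-dimethoxyphenyl]-3-{[(tert-butyldimethylsilyl)oxy]methyl}cyclopropane-1,1-dicarboxylate | COC(=O)C1(C(=O)OC)[C@H](c2cc(OC)c(OCc3ccccc3)c(OC)c2)[C@H]1CO[Si](C)(C)C(C)(C)C | intermediate
8 | dimethyl (4R)-2,5-bis[4-(benzyloxy)-3,5-dimethoxyphenyl]-4-{[(tert-butyldimethylsilyl)oxy]methyl}oxolane-3,3-dicarboxylate (not isolated; oxolane C2 and C5 not defined, 2,5-cis expected) | COC(=O)C1(C(=O)OC)C(c2cc(OC)c(OCc3ccccc3)c(OC)c2)OC(c2cc(OC)c(OCc3ccccc3)c(OC)c2)[C@H]1CO[Si](C)(C)C(C)(C)C | intermediate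
9 | dimethyl (1S,2R)-7-(benzyloxy)-1-[4-(benzyloxy)-3,5-dimethoxyphenyl]-2-{[(tert-butyldimethylsilyl)oxy]methyl}-4-hydroxy-6,8-dimethoxy-1,2,3,4-tetrahydronaphthalene-3,3-dicarboxylate (C4 epimers) | COC(=O)C1(C(=O)OC)C(O)c2cc(OC)c(OCc3ccccc3)c(OC)c2[C@H](c2cc(OC)c(OCc3ccccc3)c(OC)c2)[C@H]1CO[Si](C)(C)C(C)(C)C | intermediate
10 | dimethyl (1S,2R)-4-acetoxy-7-(benzyloxy)-1-[4-(benzyloxy)-3,5-dimethoxyphenyl]-2-{[(tert-butyldimethylsilyl)oxy]methyl}-6,8-dimethoxy-1,2,3,4-tetrahydronaphthalene-3,3-dicarboxylate (C4 epimers) | COC(=O)C1(C(=O)OC)C(OC(C)=O)c2cc(OC)c(OCc3ccccc3)c(OC)c2[C@H](c2cc(OC)c(OCc3ccccc3)c(OC)c2)[C@H]1CO[Si](C)(C)C(C)(C)C | intermediate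
11 | lithium (1S,2R)-4-acetoxy-7-(benzyloxy)-1-[4-(benzyloxy)-3,5-dimethoxyphenyl]-2-{[(tert-butyldimethylsilyl)oxy]methyl}-6,8-dimethoxy-3-(methoxycarbonyl)-1,2,3,4-tetrahydronaphthalene-3-carboxylate (not isolated; C3 and C4 epimers) | [Li+].[O-]C(=O)C1(C(=O)OC)C(OC(C)=O)c2cc(OC)c(OCc3ccccc3)c(OC)c2[C@H](c2cc(OC)c(OCc3ccccc3)c(OC)c2)[C@H]1CO[Si](C)(C)C(C)(C)C | intermediate
12 | methyl (1S,2R)-7-(benzyloxy)-1-[4-(benzyloxy)-3,5-dimethoxyphenyl]-2-{[(tert-butyldimethylsilyl)oxy]methyl}-6,8-dimethoxy-1,2-dihydronaphthalene-3-carboxylate | COC(=O)C1=Cc2cc(OC)c(OCc3ccccc3)c(OC)c2[C@H](c2cc(OC)c(OCc3ccccc3)c(OC)c2)[C@H]1CO[Si](C)(C)C(C)(C)C | intermediate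
13 | methyl (1S,2R)-2-{[(tert-butyldimethylsilyl)oxy]methyl}-7-hydroxy-1-(4-hydroxy-3,5-dimethoxyphenyl)-6,8-dimethoxy-1,2-dihydronaphthalene-3-carboxylate (not isolated) | COC(=O)C1=Cc2cc(OC)c(O)c(OC)c2[C@H](c2cc(OC)c(O)c(OC)c2)[C@H]1CO[Si](C)(C)C(C)(C)C | intermediate
14 | methyl (1S,2R)-7-hydroxy-1-(4-hydroxy-3,5-dimethoxyphenyl)-2-(hydroxymethyl)-6,8-dimethoxy-1,2-dihydronaphthalene-3-carboxylate (CNP0143100.1; 1,2-trans) | COC(=O)C1=Cc2cc(OC)c(O)c(OC)c2[C@H](c2cc(OC)c(O)c(OC)c2)[C@H]1CO | target

Total step count: 8. Longest linear sequence: 8 steps (1 → 3 → 5 → 6 → 7 → 9 → 10 → 12 → 14); aldehyde 1 enters twice, as the source of ring C in step 1 and as ring A plus C4 in step 5.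

Steps most likely to fail

1. Step 5. The cycloaddition of the 2,3-disubstituted cyclopropane may be slow, or the sequence may stop at the cycloadduct. The C1 cation may lose the C2 proton and so erase the only imported stereocentre, or the silyl ether may be cleaved on prolonged heating with the Lewis acid. The fallback sets out from 7 and 1 and comes back at 9. It runs the two bond formations as separate, individually precedented operations instead of one cascade. Sn(OTf)2 (10 mol%) in DCM at room temperature should give the aldehyde–cyclopropane (3+2) cycloadduct 8, which is isolated and purified. Treatment of 8 with BF3·OEt2 in DCM at −40 to 0 °C, the classical acid-induced rearrangement of 2,5-diaryltetrahydrofurans to 1-aryltetralins, should then give 9. Each stage can be optimised on its own, and no compound outside the compound list is made (F0).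

2. Step 7. Demethylation at the crowded malonate may be slow, the silyl ether may be partly lost, or the C3=C4 bond may migrate and the dihydronaphthalene may oxidise to the naphthalene at 140 °C. The fallback sets out from 9 and comes back at 12, bypassing 10 and 11. Me3SnOH in ClCH2CH2Cl at 80 °C should hydrolyse one of the two methyl esters under near-neutral conditions. This should give the β-hydroxy half-acid (1S,2R)-7-(benzyloxy)-1-[4-(benzyloxy)-3,5-dimethoxyphenyl]-2-{[(tert-butyldimethylsilyl)oxy]methyl}-4-hydroxy-6,8-dimethoxy-3-(methoxycarbonyl)-1,2,3,4-tetrahydronaphthalene-3-carboxylic acid F1. Dehydrative decarboxylation of F1 with N,N-dimethylformamide dineopentyl acetal in toluene at 80 °C, a known alkene synthesis from β-hydroxy acids, should then give 12 at a much lower temperature than the chloride route.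

3. Step 2. Iminium addition to the electron-rich enal may be slow, the amine may open the formyl-substituted donor–acceptor cyclopropane, enantiomeric purity may erode, and the alcohol derived in step 3 may lactonise. The fallback sets out from 3 and comes back at 7, bypassing 5 and 6. Luche reduction of 3 (NaBH4, CeCl3·7H2O, MeOH, 0 °C) should give the allylic alcohol (E)-3-[4-(benzyloxy)-3,5-dimethoxyphenyl]prop-2-en-1-ol F2. TBSCl and imidazole should convert it into the silyl ether tert-butyl{[(E)-3-(4-benzyloxy-3,5-dimethoxyphenyl)prop-2-en-1-yl]oxy}dimethylsilane F3. Enantioselective cyclopropanation of the E-alkene of F3 with the phenyliodonium ylide of dimethyl malonate, under Cu(MeCN)4PF6 (monovalent copper) and a chiral side-arm bisoxazoline ligand, should then give 7 directly. This is a known reaction class for aryl-substituted alkenes; the E geometry becomes the trans ring relationship and the ligand enantiomer is chosen for the (2S,3R) product.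

Further compounds
F0 | step 5 | none | none
F1 | step 7 | (1S,2R)-7-(benzyloxy)-1-[4-(benzyloxy)-3,5-dimethoxyphenyl]-2-{[(tert-butyldimethylsilyl)oxy]methyl}-4-hydroxy-6,8-dimethoxy-3-(methoxycarbonyl)-1,2,3,4-tetrahydronaphthalene-3-carboxylic acid (C3 and C4 epimers) | OC(=O)C1(C(=O)OC)C(O)c2cc(OC)c(OCc3ccccc3)c(OC)c2[C@H](c2cc(OC)c(OCc3ccccc3)c(OC)c2)[C@H]1CO[Si](C)(C)C(C)(C)C
F2 | step 2 | (E)-3-[4-(benzyloxy)-3,5-dimethoxyphenyl]prop-2-en-1-ol | OC/C=C/c1cc(OC)c(OCc2ccccc2)c(OC)c1
F3 | step 2 | tert-butyl{[(E)-3-(4-benzyloxy-3,5-dimethoxyphenyl)prop-2-en-1-yl]oxy}dimethylsilane | CC(C)(C)[Si](C)(C)OC/C=C/c1cc(OC)c(OCc2ccccc2)c(OC)c1
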